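# Proposed synthesis of 3,6-dibromo-2-(2,4-dibromophenoxy)phenol (12)

## The problem

The target 12 is a diaryl ether of two brominated benzene rings: ring A carries the free hydroxyl on C1, the ether oxygen on C2 and bromines on C3 and C6, and ring B is a 2,4-dibromophenyl group. There is no stereocenter, so the only thing to control is the placement of six substituents. Ring B has the pattern of 2,4-dibromophenol (6), which can be bought, and should enter intact. Ring A is the difficulty: four contiguous substituents (Br, OH, OAr, Br) with both bromines ortho to an oxygen and para to each other, a pattern that electrophilic bromination of a 1,2-dioxygenated benzene does not give, because bromine enters para to oxygen at C4 and C5. The ether bond O–C2 is flanked on ring A by two ortho substituents, and a metal-mediated etherification would have to tell its own carbon–halogen bond from four aryl C–Br bonds. These C–Br bonds exclude alkyllithium reagents, low-valent transition metals and hydrogenolysis, any aryl carbanion next to bromine can expel bromide, and the acidic phenol is best uncovered last. The feature to exploit is that C1 and C2 are adjacent and flanked symmetrically by C6–Br and C3–Br: removing both oxygens leaves 3,6-dibromobenzyne (9), whose two reactive carbons are equivalent, so a nucleophile and an electrophile can be set on C2 and C1 with no regiochemical question.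

## Retrosynthesis

**Target 12 to boronate 10.** The C1–OH bond is traced back to a C1–B bond, giving 2-[3,6-dibromo-2-(2,4-dibromophenoxy)phenyl]-4,4,5,5-tetramethyl-1,3,2-dioxaborolane (10). An aryne accepts one nucleophile and one electrophile, never two oxygen nucleophiles, and boron is the electrophile that is later exchanged for hydroxyl at the same carbon. Compound 10 is not smaller, but it is neutral, can be separated from phenolic by-products by a basic wash, and hides the acidic phenol. The forward step is a peroxide oxidation through borate ester 11, which must outrun protodeboronation of a hindered, electron-poor aryl–boron bond.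

**Boronate 10 to triflate 5 and aryloxyborane 8.** The ether bond O–C2 and the C1–B bond are cut together. Ring A becomes the aryne 9, stored as 3,6-dibromo-2-(trimethylsilyl)phenyl trifluoromethanesulfonate (5), and the other half is the O–B sigma bond of 2-(2,4-dibromophenoxy)-4,4,5,5-tetramethyl-1,3,2-dioxaborolane (8). Cutting the ether bond alone would leave a 3,6-dibromo-1,2-dioxygenated ring A to be made separately, followed by a doubly ortho-hindered etherification beside four C–Br bonds. The double cut forms both carbon–heteroatom bonds of ring A in one operation, and each fragment holds one ring with two bromines and one oxygen. The forward reaction must add the aryloxide to 9 and capture the resulting ortho-bromo aryl anion at boron before it is protonated or loses bromide; symmetry settles the regiochemistry.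

**Aryloxyborane 8 to phenol 6 and pinacolborane 7.** The B–O bond is cut. Dehydrogenative coupling is preferred to alkoxide exchange on a borate ester, which is an equilibrium and leaves an alcohol behind. The coupling is irreversible and its only by-product is a gas, which matters because 8 is hydrolytically labile and cannot be chromatographed. Both 6 and 7 are purchased.

**Triflate 5 to silyl ether 2 and phenol 1.** The S–O and C–Si bonds are cut. Compound 5 comes from lithium phenoxide 4, which arises from aryllithium 3 by an oxygen-to-carbon silyl shift, and 3 comes from (2,5-dibromophenoxy)trimethylsilane (2), the silyl ether of 2,5-dibromophenol (1). A separate C-silylation of a protected phenol would cost a protection and a deprotection, and halogen–metal exchange would attack one of the bromines that must stay. The hydrogen at C6 of 2, between the silyloxy group and a bromine, is the most acidic on the ring. The forward sequence needs an amide base to metalate there only, and the silyl shift to be faster than loss of bromide from 3.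

## Roads not taken

**Alternative 1:** Ring A is cut through C1–C6 and C2–C3. C3 to C6 with both bromines would come from 2,5-dibromothiophene 1,1-dioxide (A1), and C1–C2 with both oxygens from a bis(trimethylsilyl) ketene acetal carrying the 2,4-dibromophenoxy group on its nucleophilic carbon (A2). A [4+2] cycloaddition of A1 with A2, cheletropic loss of the sulfonyl bridge and 1,2-elimination of a silanol would give [3,6-dibromo-2-(2,4-dibromophenoxy)phenoxy]trimethylsilane (A3). On aqueous work-up A3 is desilylated to 12.

The symmetric diene removes the regiochemical question just as the symmetric aryne does, and the polarity (electron-poor diene, electron-rich alkene) is matched. This road is better than the chosen plan in two respects: no carbanion ever sits next to a bromine, and A3 arrives at the phenol oxidation level, so no C–B oxidation is needed. Its weak points lie in the partners. A1 is a non-aromatic sulfone that dimerises readily and needs forcing oxidation of an electron-poor thiophene. A2 is moisture-labile and requires double deprotonation of an aryloxyacetic acid by an amide base, although ring B has an acidic hydrogen between its two bromines. A ketene acetal and a vinyl sulfone may also combine stepwise by conjugate addition at C3 of A1, giving wrongly connected products instead of A3. In comparison, the pairing is no closer to known chemistry than the chosen key step, and the step count is about the same (five). The chosen plan offers two bench-stable aromatic partners made from phenols by routine operations, with the aryne as the only short-lived species.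

**Alternative 2:** Ring B is cut through C1'–C2' and C5'–C6'. 3,5-Dibromo-2-pyrone (A4) would be the diene and 1,4-dibromo-2-[(2-bromoethenyl)oxy]-3-methoxybenzene (A5) the dienophile. Cycloaddition, decarboxylation and dehydrobromination would close ring B as 1,4-dibromo-2-(2,4-dibromophenoxy)-3-methoxybenzene (A6). Demethylation of A6 would then give 12.

Pyrone cycloaddition–aromatisation is an established benzannulation, and the known polarity of A4 (the nucleophilic alkene terminus bonds to C6 of the pyrone) places the bromines at C2' and C4'. Every step of this road has closer precedent than the chosen key step, and that is its real advantage. Its weak points are structural. It builds the ring that can be bought as 6 and leaves the difficult ring untouched. A5 must be made from 3,6-dibromo-2-methoxyphenol (A7). A7 already holds the whole ring A pattern and needs its own directed metalation and oxidation. A5 is a poor dienophile (its oxygen lone pair is shared with an electron-poor aryl group and it bears a beta-bromine), so forcing temperatures are expected. In the aromatisation that leads to A6 the aryloxide, a good leaving group, can leave in place of bromide, destroying the ether bond just formed. In comparison, this road needs about eight steps against five. The chosen plan is shorter, makes the ring A pattern in its key step and uses ring B as purchased.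

**Alternative 3:** The C4'–Br and C2'–Br bonds of ring B are cut, leading back to 3,6-dibromo-2-phenoxyphenyl methanesulfonate (A8). Two equivalents of electrophilic bromine under Lewis-acid catalysis would brominate the phenoxy ring para and then ortho to oxygen, giving 3,6-dibromo-2-(2,4-dibromophenoxy)phenyl methanesulfonate (A9). Cleavage of the sulfonate of A9 would give 12.

Bromination of aryl ethers is thoroughly known. Ring A of A8 is deactivated by two bromines and the sulfonate, and its two ortho substituents twist it out of conjugation with the ether oxygen, so ring B should react first. This road is better than the chosen plan in one respect: a bromine-free ring B would make any anionic chemistry that builds ring A cleaner (a better nucleophile, no acidic hydrogen between two bromines, no bromine transfer). Its weak point is that the cut does not touch the real problem. The parent phenol, 3,6-dibromo-2-phenoxyphenol (A10), has the same ring A pattern. A10 would most plausibly be made by the aryne chemistry proposed here, after which mesylation to A8, bromination to A9 and sulfonate cleavage add three steps. Selectivity rests on relative rates only: C5 of ring A is para to the ether oxygen and open, and ring B can take a third bromine at C6'. In comparison, the chosen plan places the ring B bromines by purchase, beyond doubt, but its key step must tolerate them. If they prove incompatible with the aryne step, this road through A10 is the natural retreat.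

Key step: step 4

Remark on the chemistry: in step 4 the aryloxide may be delivered by 8, by its fluoride adduct or by free 2,4-dibromophenoxide in equilibrium with them; the step is written for the net equation 5 + 8 + KF.

## Route

Step 1
Reactants: 1 2,5-dibromophenol
Product: 2 (2,5-dibromophenoxy)trimethylsilane
Conditions: HN(SiMe3)2 (0.7 equiv), neat, 80 °C; volatiles removed in vacuo
Reagents that add atoms: hexamethyldisilazane, C[Si](C)(C)N[Si](C)(C)C
Why: O-Silylation of a phenol with a disilazane; the acidic dibromophenol protonates the silazane, the only by-product is volatile, and the moisture-sensitive silyl ether is taken on after evaporation.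

Step 2
Reactants: 2 (2,5-dibromophenoxy)trimethylsilane
Product: 5 3,6-dibromo-2-(trimethylsilyl)phenyl trifluoromethanesulfonate, via aryllithium 3 (not isolated), via lithium phenoxide 4 (not isolated)
Conditions: LiN(iPr)2 (1.1 equiv), THF, −78 °C; PhNTf2 (1.2 equiv), −78 °C to rt; aq NH4Cl
Reagents that add atoms: N-phenylbis(trifluoromethanesulfonimide), O=S(=O)(N(c1ccccc1)S(=O)(=O)C(F)(F)F)C(F)(F)F
Why: Directed ortho-lithiation, anionic 1,3 oxygen-to-carbon silyl shift (retro-Brook rearrangement) and O-triflation in one flask: the hydrogen at C6 of 2, between the silyloxy group and a bromine, is the most acidic, the amide base does not exchange bromine, 3 rearranges to the hindered phenoxide 4 at low temperature, and PhNTf2 sulfonylates 4 in the presence of the liberated amine.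

Step 3
Reactants: 6 2,4-dibromophenol; 7 pinacolborane
Product: 8 2-(2,4-dibromophenoxy)-4,4,5,5-tetramethyl-1,3,2-dioxaborolane
Conditions: 7 (1.1 equiv), toluene, 80 °C, argon, until gas evolution ends; evaporated, used crude
Reagents that add atoms: none
Why: Dehydrogenative O-borylation of a phenol with a hydroborane: the acidic O–H reacts with the hydridic B–H irreversibly, the by-product is a gas, and the hydrolytically labile aryloxyborane needs no purification.

Step 4
Reactants: 5 3,6-dibromo-2-(trimethylsilyl)phenyl trifluoromethanesulfonate; 8 2-(2,4-dibromophenoxy)-4,4,5,5-tetramethyl-1,3,2-dioxaborolane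
Product: 10 2-[3,6-dibromo-2-(2,4-dibromophenoxy)phenyl]-4,4,5,5-tetramethyl-1,3,2-dioxaborolane, via 3,6-dibromobenzyne 9 (not isolated)
Conditions: 8 (3 equiv), KF (1.5 equiv), 18-crown-6 (1.5 equiv), THF, 0 °C to rt, 5 added slowly; aq K2CO3 wash
Reagents that add atoms: none
Why: Proposed new method: fluoride removes the trimethylsilyl group of 5 and triflate departs, releasing the aryne 9, while fluoride also turns part of 8 into a tetracoordinate borate that hands 2,4-dibromophenoxide to the strained triple bond. The ortho-bromo aryl anion formed by this addition is captured by tricoordinate boron of a further molecule of 8, and the new borate expels 2,4-dibromophenoxide, which carries a chain, so that net the O–B sigma bond of 8 has added across C2 and C1 of ring A. The closest known reaction types are aryne insertions into element–element sigma bonds such as N–Si, S–Sn and Sn–Sn and three-component aryne couplings of a heteroatom nucleophile with a separate electrophile; the interception of a short-lived ortho-haloaryl anion by a borate ester is the in situ quench known from lithiation–borylation, but insertion of an aryne into an O–B bond has not been shown. No ring closes and no stereocenter is formed. Regioselectivity needs no control because 9 is symmetric, each aryne carbon being flanked by a C–Br bond, and the two inductively withdrawing bromines also make 9 electrophilic enough for the weakly basic aryloxide. The selectivity the step does need is kinetic, boron capture ahead of protonation, bromide loss or bromine transfer at the aryl anion, and it is secured by an aprotic medium, by 8 in excess over both 5 and fluoride, and by slow addition of 5.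

Step 5
Reactants: 10 2-[3,6-dibromo-2-(2,4-dibromophenoxy)phenyl]-4,4,5,5-tetramethyl-1,3,2-dioxaborolane
Product: 12 3,6-dibromo-2-(2,4-dibromophenoxy)phenol, via aryl borate ester 11 (not isolated)
Conditions: 30% aq H2O2, NaOH, THF, 0 °C to rt; dilute aq HCl
Reagents that add atoms: hydrogen peroxide, OO
Why: Oxidation of an arylboronic ester with alkaline hydrogen peroxide: hydroperoxide adds to boron, the aryl group migrates from boron to oxygen with retention of position to give 11, and hydrolysis releases the phenol; the aryl bromides and the diaryl ether are inert under these conditions.

## Compound list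

1 | 2,5-dibromophenol | Oc1cc(Br)ccc1Br | starting material
2 | (2,5-dibromophenoxy)trimethylsilane | C[Si](C)(C)Oc1cc(Br)ccc1Br | intermediate
3 | [3,6-dibromo-2-(trimethylsilyloxy)phenyl]lithium | [Li]c1c(Br)ccc(Br)c1O[Si](C)(C)C | intermediate
4 | lithium 3,6-dibromo-2-(trimethylsilyl)phenoxide | [Li+].[O-]c1c(Br)ccc(Br)c1[Si](C)(C)C | intermediate
5 | 3,6-dibromo-2-(trimethylsilyl)phenyl trifluoromethanesulfonate | C[Si](C)(C)c1c(Br)ccc(Br)c1OS(=O)(=O)C(F)(F)F | intermediate
6 | 2,4-dibromophenol | Oc1ccc(Br)cc1Br | starting material
7 | pinacolborane (4,4,5,5-tetramethyl-1,3,2-dioxaborolane) | CC1(C)OBOC1(C)C | starting material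
8 | 2-(2,4-dibromophenoxy)-4,4,5,5-tetramethyl-1,3,2-dioxaborolane | CC1(C)OB(Oc2ccc(Br)cc2Br)OC1(C)C | intermediate
9 | 3,6-dibromobenzyne (3,6-dibromo-1,2-didehydrobenzene) | BrC1=CC=C(Br)C#C1 | intermediate
10 | 2-[3,6-dibromo-2-(2,4-dibromophenoxy)phenyl]-4,4,5,5-tetramethyl-1,3,2-dioxaborolane | CC1(C)OB(c2c(Br)ccc(Br)c2Oc2ccc(Br)cc2Br)OC1(C)C | intermediate
11 | 2-[3,6-dibromo-2-(2,4-dibromophenoxy)phenoxy]-4,4,5,5-tetramethyl-1,3,2-dioxaborolane | CC1(C)OB(Oc2c(Br)ccc(Br)c2Oc2ccc(Br)cc2Br)OC1(C)C | intermediate
12 | 3,6-dibromo-2-(2,4-dibromophenoxy)phenol | Oc1c(Br)ccc(Br)c1Oc1ccc(Br)cc1Br | target

## Step count and least certain steps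

Total steps: 5. Longest linear sequence: 4 steps (steps 1, 2, 4 and 5, from 1 through 2, 5 and 10 to 12). Step 3 is a one-step side branch.

**Step 4 (key step).** The most likely failure is that the aryl anion formed after aryloxide addition is protonated, sheds bromide to give a second aryne, or takes bromine from another aryl bromide before boron captures it. It is a carbanion next to bromine in a flask full of polybrominated arenes, and part of the boron is tied up by fluoride.

The fallback uses known chemistry, sets out from 1 and comes back to the route at 12; the aryne disconnection is given up. Phenol 1 is protected with MOMCl and iPr2NEt as 1,4-dibromo-2-(methoxymethoxy)benzene (F1). F1 is metalated between its two directing groups by LiN(iPr)2 in the presence of B(OiPr)3 at −78 °C (in situ quench), giving after aqueous work-up [3,6-dibromo-2-(methoxymethoxy)phenyl]boronic acid (F2). H2O2 oxidises F2 to 3,6-dibromo-2-(methoxymethoxy)phenol (F3). F3 is O-arylated without a transition metal by (2,4-dibromophenyl)(2,4,6-trimethoxyphenyl)iodonium 4-methylbenzenesulfonate (F4), with KOtBu in THF, to give 1,4-dibromo-2-(2,4-dibromophenoxy)-3-(methoxymethoxy)benzene (F5). F4 is made in one pot from 2,4-dibromo-1-iodobenzene, mCPBA, 4-methylbenzenesulfonic acid and 1,3,5-trimethoxybenzene. Finally, HCl in MeOH removes the acetal of F5 and gives 12.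

**Step 2.** The most likely failure is loss of bromide from the lithiated ring or migration of bromine before the silyl group has shifted, because 3 carries a bromine on the neighbouring carbon. Attack of the amide at silicon is a lesser risk.

The fallback sets out from 1 and comes back to the route at 5; the carbanion is trapped by an external silyl chloride as it forms, so no rearrangement is needed. Phenol 1 is converted with 3,4-dihydro-2H-pyran and catalytic pyridinium 4-methylbenzenesulfonate into racemic 2-(2,5-dibromophenoxy)oxane (F6). LiN(iPr)2 is added to F6 and Me3SiCl in THF at −78 °C to give racemic [3,6-dibromo-2-(oxan-2-yloxy)phenyl]trimethylsilane (F7). Pyridinium 4-methylbenzenesulfonate in MeOH cleaves the acetal of F7 and frees 3,6-dibromo-2-(trimethylsilyl)phenol (F8) under conditions mild enough to spare the aryl–silicon bond. Tf2O and pyridine in CH2Cl2 at 0 °C then convert F8 into 5.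

**Step 5.** The most likely failure is protodeboronation in competition with oxidation. The aryl–boron bond is shielded from hydroperoxide by bromine and aryloxy groups and, being electron-poor, is cleaved by aqueous base.

The fallback sets out from 10 and comes back to the route at 12; it uses a different boron species and a non-basic electrophilic oxidant. KHF2 in MeOH/H2O converts 10 into potassium [3,6-dibromo-2-(2,4-dibromophenoxy)phenyl]trifluoroborate (F9). KHSO5 (as 2KHSO5·KHSO4·K2SO4) in acetone/H2O at rt then oxidises F9 to 12.

**Step 3.** The most likely failure is incomplete coupling, or scrambling of the ligands on boron and hydrolysis by adventitious water, since the B–O bond of an electron-poor aryloxide is labile.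

The fallback sets out from 6 and comes back to the route at 8, and makes no new compound: ester exchange of 6 with 2-isopropoxy-4,4,5,5-tetramethyl-1,3,2-dioxaborolane in refluxing toluene, with the liberated alcohol removed by distillation.

## Further compounds

F1 | step 4 | 1,4-dibromo-2-(methoxymethoxy)benzene | COCOc1cc(Br)ccc1Br
F2 | step 4 | [3,6-dibromo-2-(methoxymethoxy)phenyl]boronic acid | COCOc1c(Br)ccc(Br)c1B(O)O
F3 | step 4 | 3,6-dibromo-2-(methoxymethoxy)phenol | COCOc1c(Br)ccc(Br)c1O
F4 | step 4 | (2,4-dibromophenyl)(2,4,6-trimethoxyphenyl)iodonium 4-methylbenzenesulfonate | COc1cc(OC)c([I+]c2ccc(Br)cc2Br)c(OC)c1.Cc1ccc(S(=O)(=O)[O-])cc1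
F5 | step 4 | 1,4-dibromo-2-(2,4-dibromophenoxy)-3-(methoxymethoxy)benzene | COCOc1c(Br)ccc(Br)c1Oc1ccc(Br)cc1Br
F6 | step 2 | 2-(2,5-dibromophenoxy)oxane (racemic) | Brc1ccc(Br)c(OC2CCCCO2)c1
F7 | step 2 | [3,6-dibromo-2-(oxan-2-yloxy)phenyl]trimethylsilane (racemic) | C[Si](C)(C)c1c(Br)ccc(Br)c1OC1CCCCO1
F8 | step 2 | 3,6-dibromo-2-(trimethylsilyl)phenol | C[Si](C)(C)c1c(Br)ccc(Br)c1O
F9 | step 5 | potassium [3,6-dibromo-2-(2,4-dibromophenoxy)phenyl]trifluoroborate | [K+].F[B-](F)(F)c1c(Br)ccc(Br)c1Oc1ccc(Br)cc1Br
F0 | step 3 | none | none
A1 | alternative 1 | 2,5-dibromothiophene 1,1-dioxide | O=S1(=O)C(Br)=CC=C1Br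
A2 | alternative 1 | {[2-(2,4-dibromophenoxy)ethene-1,1-diyl]bis(oxy)}bis(trimethylsilane) | C[Si](C)(C)OC(O[Si](C)(C)C)=COc1ccc(Br)cc1Br
A3 | alternative 1 | [3,6-dibromo-2-(2,4-dibromophenoxy)phenoxy]trimethylsilane | C[Si](C)(C)Oc1c(Br)ccc(Br)c1Oc1ccc(Br)cc1Br
A4 | alternative 2 | 3,5-dibromo-2H-pyran-2-one | O=c1occ(Br)cc1Br
A5 | alternative 2 | 1,4-dibromo-2-{[(E)-2-bromoethenyl]oxy}-3-methoxybenzene | COc1c(Br)ccc(Br)c1O/C=C/Br
A6 | alternative 2 | 1,4-dibromo-2-(2,4-dibromophenoxy)-3-methoxybenzene | COc1c(Br)ccc(Br)c1Oc1ccc(Br)cc1Br
A7 | alternative 2 | 3,6-dibromo-2-methoxyphenol | COc1c(Br)ccc(Br)c1O
A8 | alternative 3 | 3,6-dibromo-2-phenoxyphenyl methanesulfonate | CS(=O)(=O)Oc1c(Br)ccc(Br)c1Oc1ccccc1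
A9 | alternative 3 | 3,6-dibromo-2-(2,4-dibromophenoxy)phenyl methanesulfonate | CS(=O)(=O)Oc1c(Br)ccc(Br)c1Oc1ccc(Br)cc1Br
A10 | alternative 3 | 3,6-dibromo-2-phenoxyphenol | Oc1c(Br)ccc(Br)c1Oc1ccccc1
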